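(The earlier runs and the new flask were computed with made-up constants; scatter was added.)

Take the summer run first: its Ja does not follow one time constant. The constant that leaves 40.2% at 0.125 d leaves 4.78% at 0.417 d, yet the reading there is 0%, so Ja falls faster than that.

- summer: Ja 0.97 M; Jb 2.7 M; run made earlier
- flask: Ja 0.97 M; Jb 1.94 M; time 10 d

- summer (time / d: Jd / %, Ja / %): 0.125: 46.2, 40.2; 0.417: 22.3, 0; 1.25: 1.6, 1.4; 4.00: 0.4, 1.4; 12.0: 0.5, 0

(each reading ± 1 percentage point)

1. the moment within 10 d at which there is most Jd
2. the amount of Jd, in percent of the Ja charged, at that time

- the numbers in the tables scatter with a standard deviation of 1 percentage point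

I therefore suppose autocatalysis: Jd is made in proportion to Jb times Jd times the Ja left, and used in proportion to Jb times Jd. Dividing one pace by the other cancels Jb and Jd. With a the fraction of Ja left and p the fraction present as Jd, this integrates to p = 1 − a + b ln a.

The first summer reading gives 0.149 for b, the balance fraction: the fraction of Ja left when Jd is used as fast as it is made. Jd peaks at a = b, so my height for this flask, charged with the same Ja, is 56.7%.

But b holds no clock, so one number is not enough for the time. Stretching the summer interval between the first two readings by the Jb ratio 1.39, I place the peak between 0.174 d and 0.580 d.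

The forecast says 50% at 0.25 d. It also holds that “the peak height stays about the same”, but its height is lower than mine.

The flask gives 60.3% at 0.243 d, with Ja at 12.9% there, against the 14.9% of my b, which is read off one scattered pair of readings.

    Ja + Jb + Jd → 2 Jd (k = 0.0226 L² mol⁻² min⁻¹)
    Ja + Jb → Jd (k = 3.71 × 10⁻⁶ L mol⁻¹ min⁻¹)
    Jb + Jd → Je (k = 0.00283 L mol⁻¹ min⁻¹)
    Ja → Jc (k = 1.85 × 10⁻⁵ min⁻¹)

In my supposed paces the balance sits at one concentration of Ja, so as a fraction of the charge b goes inversely with the Ja charged: with 1.6 M of Ja and the same Jb it falls to 0.0905, which gives a height of 69.2%; that neighbour flask reaches 72.0%.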